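What is left of the catalyst once the added ligand has taken its share? We follow that leftover; the runs differ in it.

| flask | substrate | catalyst | added ligand | remark | time |
|---|---|---|---|---|---|
| Friday's | 1.1 M (fed, over 12 h) | 0.07 mol% | 1.8 mM | run made earlier; the fed solution adds 1.0 times the starting volume |  |
| Monday's | 1.1 M (fed, over 12 h) | 0.28 mol% | 1.8 mM | run made earlier; the fed solution adds 1.0 times the starting volume |  |
| Sunday's | 1.7 M (fed, over 12 h) | 0.14 mol% | 1.8 mM | run made earlier; the fed solution adds 1.0 times the starting volume |  |
| flask | 1.1 M (fed, over 12 h) | 0.14 mol% | 1.8 mM | the fed solution adds 1.0 times the starting volume | 15 d |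

| run | time / d | target / % | substrate / % |
|---|---|---|---|
| Friday's | 0.208 | 10.6 | 29.6 |
| Friday's | 0.833 | 65.0 | 21.6 |
| Friday's | 4.00 | 36.6 | 3.3 |
| Friday's | 15.0 | 25.6 | 3.9 |
| Monday's | 0.208 | 6.6 | 30.0 |
| Monday's | 0.833 | 36.9 | 20.5 |
| Monday's | 4.00 | 18.6 | 4.8 |
| Monday's | 15.0 | 3.1 | 0 |
| Sunday's | 0.208 | 9.3 | 30.1 |
| Sunday's | 0.833 | 43.2 | 19.6 |
| Sunday's | 4.00 | 23.9 | 2.8 |
| Sunday's | 15.0 | 7.3 | 0 |

(scatter of a reading: 1 percentage point)

- percentages count the substrate that a species holds: one idle adduct counts as two
- target is meant together with its idle adduct
- every charge counts on the volume at the start, and the solution that is fed holds the whole dose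
- candidate steps: substrate <-> target; target + catalyst <-> isomer of the product A + catalyst; isomer of the product A + catalyst <-> isomer of the product B + catalyst; substrate + target <-> idle adduct; catalyst + added ligand <-> idle complex
- percentages count the whole charge, also what has not yet gone in
- in an amount of target, one idle adduct counts as one target

1. the best time, 15 d at the latest, for target
2. the amount of target, in percent of the substrate charged, at that time
3. earliest time at which at least nineteen twentieths of that best amount are there, in d
4. latest time at which they still are, in d

In the flask the catalyst is charged in the smaller amount, so it is the limiting reagent of the binding. For the flask, catalyst charge minus ligand charge, per starting volume, is −0.260 mM; we call this the leftover. A negative value is a balance on paper, not a free amount. The same balance gives −1.03 mM for Friday's run, 0.580 mM for Sunday's and 1.28 mM for Monday's.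

We reckon at 0.833 d, since in each run target stands higher there than at 0.208 d or 4.00 d.

First, the main step, substrate to target. Substrate reads 21.6%, 20.5% and 19.6% on Friday's, Monday's and Sunday's runs, close together though the catalyst differs. Taking their mean, target could stand at:

79.4%

Second, the catalysed loss of target to isomer of the product A. We call the gap what neither target nor substrate holds. It reads 13.4% on Friday's run, 37.2% on Sunday's and 42.6% on Monday's, rising with the leftover. Friday's gap brings target down to 66.0%.

Third, the leftover places the flask between Friday's and Sunday's runs, and the remaining steps stay inside the gap as read: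

gap = 24.8%

target = 54.7%

The forecast, holding that “free catalyst in the flask lies between Friday's and Sunday's”, gives 55% (range 49% to 61%) at 0.82 d, with a window from 0.65 d to 1.07 d.

The flask gives 51.9% at 0.845 d, with the window asked for running from 0.668 d to 1.10 d, so our reckoning stands 2.8 percentage points high.

    substrate ⇌ target (K = 9.23, k = 0.133 h⁻¹)
    target + catalyst ⇌ isomer of the product A + catalyst, rate k2*[catalyst]*[target] forward; the back reaction follows from the equilibrium constant (K = 2.00, k = 191 M⁻¹ h⁻¹)
    isomer of the product A + catalyst ⇌ isomer of the product B + catalyst, rate k3*[catalyst]*[isomer of the product A] forward; the back reaction follows from the equilibrium constant (K = 25.0, k = 15.3 M⁻¹ h⁻¹)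
    substrate + target ⇌ idle adduct, settled at all times (K = 0.291 M⁻¹)
    catalyst + added ligand ⇌ idle complex, settled at all times (K = 4200 M⁻¹)

The leftover of −0.260 mM does not mean that no catalyst is free: at 0.845 d the flask holds 36.6% of its catalyst free and 63.4% as idle complex. The largest single effect on the peak is the loss of target to isomer of the product A: the same flask without that step peaks at 89.1% against 51.9%. The parking of catalyst as idle complex works the other way, as one part of the picture: without it the flask peaks at 37.3%, and earlier, at 0.750 d against 0.845 d.

Take a neighbour of the flask with 4.5 × 10⁻⁴ M of added ligand. Its leftover is 1.09 mM, between Sunday's and Monday's, so our estimate of the gap is 41.1% and of target about 38.3%. The computed best there is 40.5%.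

The readings come from a simulation for substances that don't exist, and the scatter is random.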